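**Plan**

Locants (germacrane numbering): ten-membered carbocycle C1–C10; ring enoate C1=C10 with CO2Me (C14) on C10; CH2OH (C15) on C4; γ-lactone O–C6 / C7–C11(=C13)–C12(=O); isobutyrate on C8.
Retrosynthesis: Si–O (last step); then the allylic C(sp2)–C(sp3) bond C1–C2 of the ten-membered ring, which gives an open chain with an (E)-β-iodoacrylate at C1 and an N-acyloxyphthalimide one carbon beyond C2; then the C8–O ester bond (with inversion), C7–C8 (Barbier), C6–C7 (carbonyl allylation) and C3–C4 (Michael addition).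
Forward: west chain (C2–C6, C15 and the carboxyl carbon that later leaves as CO2) → α-methylene-γ-lactone (first ring, C6–C7 bond) → 3-(bromomethyl)butenolide → indium Barbier coupling with the iodoacrylate aldehyde (C7–C8 bond, all carbons in place) → isobutyrate → acid → redox-active ester → electrochemical nickel-mediated closure of the ten-membered ring (second ring) → desilylation.
Stereochemistry: C4 from an Evans oxazolidinone; C6 from the chiral iridium catalyst; C7 relayed from C6 (addition anti to the C6 substituent on the butenolide); C8 from the closed transition state of the Barbier step followed by Mitsunobu inversion; the C1=C10 geometry from the (E)-iodoacrylic acid synthesis, retained in the coupling.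
Enabling feature: C1 is the β-carbon of an α-substituted acrylate whose ring bonds C2–C1=C10–C9 are cis, and C2 is a plain CH2; an iodine on C1 syn to C9 and a carboxyl on C2 therefore program the closure, and the trans-fused five-membered lactone at C6–C7 turns both chain arms to the same side.

Key step: step 16

Remarks on the chemistry: TBDPS = tert-butyldiphenylsilyl (TBDPSO = its ether). Carbonate 10 is assumed to be purchasable. The ligand enantiomer in step 6 is the one expected to give the 6R carbinol; its antipode would give the C6 epimer.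

**Step 1**
Reactants: 1 (S)-4-benzyl-1,3-oxazolidin-2-one; 2 pent-4-enoyl chloride
Product: 3 (S)-4-benzyl-3-(pent-4-enoyl)-1,3-oxazolidin-2-one
Conditions: n-BuLi, THF, −78 °C; then 2, −78 → 0 °C
Reagents that add atoms: none
Why: N-acylation of the lithiated Evans oxazolidinone by the acid chloride (acyl substitution) gives the imide that carries C4, C5, C6 and C15.

**Step 2**
Reactants: 3 (S)-4-benzyl-3-(pent-4-enoyl)-1,3-oxazolidin-2-one; 4 tert-butyl acrylate
Product: 5 tert-butyl (S)-4-[(S)-4-benzyl-2-oxo-1,3-oxazolidine-3-carbonyl]hept-6-enoate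
Conditions: TiCl4/Ti(OiPr)4 (3:1, giving TiCl3(OiPr)), i-Pr2NEt, CH2Cl2, 0 °C; then 4, 0 °C
Reagents that add atoms: none
Why: Evans asymmetric Michael addition, in which the chelated Z-titanium enolate of 3 adds to the acrylate from the face away from the benzyl group (the sense of Evans alkylation), should set C4 as S and bring in C3, C2 and the carboxyl carbon that is later expelled as CO2.

**Step 3**
Reactants: 5 tert-butyl (S)-4-[(S)-4-benzyl-2-oxo-1,3-oxazolidine-3-carbonyl]hept-6-enoate
Product: 6 tert-butyl (S)-4-(hydroxymethyl)hept-6-enoate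
Conditions: LiBH4, MeOH (1 equiv), THF, 0 °C
Reagents that add atoms: none
Why: Reductive cleavage of the acyl oxazolidinone (hydride reduction of the activated imide carbonyl, much faster than of the tert-butyl ester) frees the C15 alcohol without touching C4.

**Step 4**
Reactants: 6 tert-butyl (S)-4-(hydroxymethyl)hept-6-enoate
Product: 7 tert-butyl (S)-4-(TBDPSO-methyl)hept-6-enoate
Conditions: TBDPSCl, imidazole, DMF, rt
Reagents that add atoms: tert-butyl(chloro)diphenylsilane (TBDPSCl), CC(C)(C)[Si](Cl)(c1ccccc1)c1ccccc1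
Why: Silylation of the primary alcohol (imidazole-mediated silyl transfer) gives a TBDPS ether that should survive the later acid, metal and electrochemical steps.

**Step 5**
Reactants: 7 tert-butyl (S)-4-(TBDPSO-methyl)hept-6-enoate
Product: 9 tert-butyl (S)-4-(TBDPSO-methyl)-6-oxohexanoate, via ozonide 8 (not isolated)
Conditions: O3, CH2Cl2, −78 °C; then PPh3, −78 °C → rt
Reagents that add atoms: ozone, [O-][O+]=O
Why: Ozonolysis of the only alkene with reductive work-up (1,3-dipolar cycloaddition and cycloreversion, then phosphine reduction of the ozonide) unveils the C6 aldehyde.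

**Step 6**
Reactants: 9 tert-butyl (S)-4-(TBDPSO-methyl)-6-oxohexanoate; 10 methyl 2-{[(tert-butoxycarbonyl)oxy]methyl}acrylate
Product: 12 tert-butyl (S)-4-(TBDPSO-methyl)-5-[(R)-4-methylidene-5-oxooxolan-2-yl]pentanoate, via hydroxy ester 11 (not isolated)
Conditions: [Ir(cod)Cl]2 (2.5 mol%), (S)-SEGPHOS (5 mol%), 4-cyano-3-nitrobenzoic acid (10 mol%), Cs2CO3 (20 mol%), i-PrOH (2 equiv), THF, 60 °C
Reagents that add atoms: none
Why: Krische-type iridium-catalysed transfer-hydrogenative 2-(alkoxycarbonyl)allylation, in which the allyliridium formed from 10 and 2-propanol adds to the aldehyde through a closed chair transition state whose face is chosen by the SEGPHOS ligand (catalyst control, the remote C4 centre has little say), should set C6 as R, and the hydroxy ester lactonizes to the α-methylene-γ-butyrolactone.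

**Step 7**
Reactants: 12 tert-butyl (S)-4-(TBDPSO-methyl)-5-[(R)-4-methylidene-5-oxooxolan-2-yl]pentanoate
Product: 14 tert-butyl (S)-5-[(R)-4-(bromomethyl)-5-oxo-2,5-dihydrofuran-2-yl]-4-(TBDPSO-methyl)pentanoate, via dibromide 13 (not isolated)
Conditions: Br2, CH2Cl2, 0 °C; then Et3N, 0 °C
Reagents that add atoms: bromine, BrBr
Why: Bromination–dehydrobromination (Br2 adds to the exocyclic C11=C13 bond, Et3N removes HBr across C7–C11 by E2 toward the conjugated butenolide) moves the double bond into the ring and leaves an allylic bromide at C13, a known route from α-methylene lactones to 3-(bromomethyl)furan-2(5H)-ones; short contact with the base should keep the γ-centre C6 intact.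

**Step 8**
Reactants: 15 dimethyl malonate; 16 2-bromo-1,1-dimethoxyethane
Product: 17 dimethyl 2-(2,2-dimethoxyethyl)malonate
Conditions: NaH, NaI (cat.), DMF, 90 °C
Reagents that add atoms: none
Why: SN2 alkylation of sodium dimethyl malonate (malonic ester synthesis) attaches the masked C8 aldehyde and C9 to the future C10.

**Step 9**
Reactants: 17 dimethyl 2-(2,2-dimethoxyethyl)malonate
Product: 18 dimethyl 2-(diiodomethyl)-2-(2,2-dimethoxyethyl)malonate
Conditions: NaH, CHI3, Et2O, reflux
Reagents that add atoms: iodoform, IC(I)I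
Why: Diiodomethylation of the malonate anion with iodoform (C-alkylation through diiodocarbene or halophilic attack) installs the future C1 with both iodines.

**Step 10**
Reactants: 18 dimethyl 2-(diiodomethyl)-2-(2,2-dimethoxyethyl)malonate
Product: 19 (E)-2-(2,2-dimethoxyethyl)-3-iodoprop-2-enoic acid
Conditions: KOH, EtOH–H2O (3:1), reflux; then cold 1 M HCl to pH 3
Reagents that add atoms: potassium hydroxide, [K+].[OH-]
Why: Saponification followed by decarboxylative anti-elimination of iodide (Grob-type fragmentation, the established route from diiodomethyl malonates to (E)-3-iodo-2-alkylacrylic acids) should give the acid with iodine trans to the carboxyl and cis to C9.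

**Step 11**
Reactants: 19 (E)-2-(2,2-dimethoxyethyl)-3-iodoprop-2-enoic acid
Product: 20 methyl (E)-2-(2,2-dimethoxyethyl)-3-iodoprop-2-enoate
Conditions: MeI, K2CO3, DMF, rt
Reagents that add atoms: iodomethane, CI
Why: O-alkylation of the potassium carboxylate (SN2 esterification) gives the C14 methyl ester without isomerizing the iodoalkene.

**Step 12**
Reactants: 14 tert-butyl (S)-5-[(R)-4-(bromomethyl)-5-oxo-2,5-dihydrofuran-2-yl]-4-(TBDPSO-methyl)pentanoate; 20 methyl (E)-2-(2,2-dimethoxyethyl)-3-iodoprop-2-enoate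
Product: 22 tert-butyl (4S)-4-(TBDPSO-methyl)-5-{(2R,3R)-3-[(1S,3E)-1-hydroxy-4-iodo-3-(methoxycarbonyl)but-3-en-1-yl]-4-methylidene-5-oxooxolan-2-yl}pentanoate, via aldehyde 21 (not isolated)
Conditions: 20, 1 M aq. HCl (cat.), THF–H2O, rt; then 14, indium powder, rt
Reagents that add atoms: water, O
Why: Acetal hydrolysis frees the aldehyde, and the indium-mediated Barbier allylation (known for 3-(bromomethyl)furan-2(5H)-ones) joins C7 to C8 by γ-attack of the allylindium, which restores the exocyclic C11=C13 methylene; the aldehyde should add anti to the C6 substituent (6,7-trans lactone, C7 set) and, through a Zimmerman–Traxler chair with the ring-locked E-type allyl metal, give the anti (8S) carbinol.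

**Step 13**
Reactants: 22 tert-butyl (4S)-4-(TBDPSO-methyl)-5-{(2R,3R)-3-[(1S,3E)-1-hydroxy-4-iodo-3-(methoxycarbonyl)but-3-en-1-yl]-4-methylidene-5-oxooxolan-2-yl}pentanoate
Product: 23 tert-butyl (4S)-4-(TBDPSO-methyl)-5-{(2R,3S)-3-[(1R,3E)-4-iodo-3-(methoxycarbonyl)-1-(2-methylpropanoyloxy)but-3-en-1-yl]-4-methylidene-5-oxooxolan-2-yl}pentanoate
Conditions: i-PrCO2H, PPh3, DIAD, toluene, 0 °C → rt
Reagents that add atoms: 2-methylpropanoic acid, CC(C)C(=O)O
Why: Mitsunobu esterification, in which the alkoxyphosphonium of the 8S alcohol is displaced by isobutyrate in an SN2 step, installs the 2-methylpropanoate and corrects C8 to R in one operation.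

**Step 14**
Reactants: 23 tert-butyl (4S)-4-(TBDPSO-methyl)-5-{(2R,3S)-3-[(1R,3E)-4-iodo-3-(methoxycarbonyl)-1-(2-methylpropanoyloxy)but-3-en-1-yl]-4-methylidene-5-oxooxolan-2-yl}pentanoate
Product: 24 (4S)-4-(TBDPSO-methyl)-5-{(2R,3S)-3-[(1R,3E)-4-iodo-3-(methoxycarbonyl)-1-(2-methylpropanoyloxy)but-3-en-1-yl]-4-methylidene-5-oxooxolan-2-yl}pentanoic acid
Conditions: TFA–CH2Cl2 (1:4), 0 °C
Reagents that add atoms: none
Why: Acidolysis of the tert-butyl ester (E1 loss of isobutene) frees the carboxylic acid, while the TBDPS ether, the other esters, the lactone and the iodoalkene should tolerate cold TFA.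

**Step 15**
Reactants: 24 (4S)-4-(TBDPSO-methyl)-5-{(2R,3S)-3-[(1R,3E)-4-iodo-3-(methoxycarbonyl)-1-(2-methylpropanoyloxy)but-3-en-1-yl]-4-methylidene-5-oxooxolan-2-yl}pentanoic acid
Product: 25 1,3-dioxoisoindolin-2-yl (4S)-4-(TBDPSO-methyl)-5-{(2R,3S)-3-[(1R,3E)-4-iodo-3-(methoxycarbonyl)-1-(2-methylpropanoyloxy)but-3-en-1-yl]-4-methylidene-5-oxooxolan-2-yl}pentanoate
Conditions: N-hydroxyphthalimide, DIC, DMAP (cat.), CH2Cl2, rt
Reagents that add atoms: N-hydroxyphthalimide, O=C1N(O)C(=O)c2ccccc12
Why: Carbodiimide-mediated (Steglich-type) esterification gives the redox-active ester that serves as the precursor of the C2 radical.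

**Step 16**
Reactants: 25 1,3-dioxoisoindolin-2-yl (4S)-4-(TBDPSO-methyl)-5-{(2R,3S)-3-[(1R,3E)-4-iodo-3-(methoxycarbonyl)-1-(2-methylpropanoyloxy)but-3-en-1-yl]-4-methylidene-5-oxooxolan-2-yl}pentanoate
Product: 26 methyl (3aS,4R,6E,10S,11aR)-10-(TBDPSO-methyl)-3-methylidene-4-(2-methylpropanoyloxy)-2-oxo-2,3,3a,4,5,8,9,10,11,11a-decahydrocyclodeca[b]furan-6-carboxylate
Conditions: NiCl2·6H2O (0.5 equiv), 2,2'-bipyridine (0.5 equiv), AgNO3 (0.3 equiv), LiCl, DMF, Mg anode, RVC cathode, constant current, rt; 25 added by syringe pump over 10 h (final 2 mM)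
Reagents that add atoms: none
Why: Proposed new method: zerovalent nickel (bipyridine-ligated, formed at the cathode) should insert into the C1–I bond of the (E)-β-iodoacrylate, and single-electron reduction of the N-acyloxyphthalimide at the other chain end (by low-valent nickel or the silver-coated cathode) releases phthalimide anion and CO2 to leave a primary radical at C2, which is captured by the divalent alkenylnickel, after which reductive elimination from the trivalent nickel species forges the C1–C2 bond. The closest known reaction type is the intermolecular nickel-electrocatalytic decarboxylative alkenylation of redox-active esters with alkenyl halides (and, for ring closure at an alkenylnickel, the Nozaki–Hiyama–Kishi macrocyclization); the intramolecular medium-ring mode is what is new. The one ring closed is the ten-membered carbocycle, formed not by radical addition to an alkene but by C(sp3)–C(sp2) reductive elimination from an eleven-membered nickelacycle. No stereocentre is created; the alkene geometry is carried over from 25 with retention at C1, so that C2 ends cis to C9 across C1=C10 (E by the sequence rules, cis within the ring). The step needs cyclization to beat oligomerization, hydrodecarboxylation and 8-endo addition of the C2 radical to the C11=C13 methylene lactone; slow addition of 25 into a cell that holds nickel in excess over the substrate present (each chain is metalated at C1 before its ester is reduced), the trans-fused lactone turn at C6–C7 and the iodine already syn to C9 should secure this.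

**Step 17**
Reactants: 26 methyl (3aS,4R,6E,10S,11aR)-10-(TBDPSO-methyl)-3-methylidene-4-(2-methylpropanoyloxy)-2-oxo-2,3,3a,4,5,8,9,10,11,11a-decahydrocyclodeca[b]furan-6-carboxylate
Product: 27 methyl (3aS,4R,6E,10S,11aR)-10-(hydroxymethyl)-3-methylidene-4-(2-methylpropanoyloxy)-2-oxo-2,3,3a,4,5,8,9,10,11,11a-decahydrocyclodeca[b]furan-6-carboxylate
Conditions: HF·pyridine, pyridine–THF, 0 °C → rt
Reagents that add atoms: none
Why: Fluoride-induced Si–O cleavage (desilylation) with buffered HF·pyridine frees the C15 alcohol and should leave the methylene lactone, both esters and the enoate untouched.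

**Compound list**

1 | (S)-4-benzyl-1,3-oxazolidin-2-one | O=C1N[C@@H](Cc2ccccc2)CO1 | starting material
2 | pent-4-enoyl chloride | C=CCCC(=O)Cl | starting material
3 | (S)-4-benzyl-3-(pent-4-enoyl)-1,3-oxazolidin-2-one | C=CCCC(=O)N1[C@@H](Cc2ccccc2)COC1=O | intermediate
4 | tert-butyl acrylate | C=CC(=O)OC(C)(C)C | starting material
5 | tert-butyl (S)-4-[(S)-4-benzyl-2-oxo-1,3-oxazolidine-3-carbonyl]hept-6-enoate | C=CC[C@@H](C(=O)N1[C@@H](Cc2ccccc2)COC1=O)CCC(=O)OC(C)(C)C | intermediate
6 | tert-butyl (S)-4-(hydroxymethyl)hept-6-enoate | C=CC[C@@H](CO)CCC(=O)OC(C)(C)C | intermediate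
7 | tert-butyl (S)-4-(TBDPSO-methyl)hept-6-enoate | C=CC[C@@H](CO[Si](c1ccccc1)(c1ccccc1)C(C)(C)C)CCC(=O)OC(C)(C)C | intermediate
8 | tert-butyl (4S)-4-(TBDPSO-methyl)-5-(1,2,4-trioxolan-3-yl)pentanoate (ozonide) | C1OOC(C[C@@H](CO[Si](c2ccccc2)(c2ccccc2)C(C)(C)C)CCC(=O)OC(C)(C)C)O1 | intermediate
9 | tert-butyl (S)-4-(TBDPSO-methyl)-6-oxohexanoate | O=CC[C@@H](CO[Si](c1ccccc1)(c1ccccc1)C(C)(C)C)CCC(=O)OC(C)(C)C | intermediate
10 | methyl 2-{[(tert-butoxycarbonyl)oxy]methyl}acrylate | C=C(COC(=O)OC(C)(C)C)C(=O)OC | starting material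
11 | 9-tert-butyl 1-methyl (4R,6S)-6-(TBDPSO-methyl)-4-hydroxy-2-methylidenenonanedioate | C=C(C[C@H](O)C[C@@H](CO[Si](c1ccccc1)(c1ccccc1)C(C)(C)C)CCC(=O)OC(C)(C)C)C(=O)OC | intermediate
12 | tert-butyl (S)-4-(TBDPSO-methyl)-5-[(R)-4-methylidene-5-oxooxolan-2-yl]pentanoate | C=C1C(=O)O[C@H](C[C@@H](CO[Si](c2ccccc2)(c2ccccc2)C(C)(C)C)CCC(=O)OC(C)(C)C)C1 | intermediate
13 | tert-butyl (4S)-5-[(2R)-4-bromo-4-(bromomethyl)-5-oxooxolan-2-yl]-4-(TBDPSO-methyl)pentanoate (both epimers at the CBr carbon) | O=C1O[C@H](C[C@@H](CO[Si](c2ccccc2)(c2ccccc2)C(C)(C)C)CCC(=O)OC(C)(C)C)CC1(Br)CBr | intermediate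
14 | tert-butyl (S)-5-[(R)-4-(bromomethyl)-5-oxo-2,5-dihydrofuran-2-yl]-4-(TBDPSO-methyl)pentanoate | O=C1O[C@H](C[C@@H](CO[Si](c2ccccc2)(c2ccccc2)C(C)(C)C)CCC(=O)OC(C)(C)C)C=C1CBr | intermediate
15 | dimethyl malonate | COC(=O)CC(=O)OC | starting material
16 | 2-bromo-1,1-dimethoxyethane | COC(CBr)OC | starting material
17 | dimethyl 2-(2,2-dimethoxyethyl)malonate | COC(=O)C(CC(OC)OC)C(=O)OC | intermediate
18 | dimethyl 2-(diiodomethyl)-2-(2,2-dimethoxyethyl)malonate | COC(=O)C(CC(OC)OC)(C(I)I)C(=O)OC | intermediate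
19 | (E)-2-(2,2-dimethoxyethyl)-3-iodoprop-2-enoic acid | COC(OC)C/C(C(=O)O)=C\I | intermediate
20 | methyl (E)-2-(2,2-dimethoxyethyl)-3-iodoprop-2-enoate | COC(OC)C/C(C(=O)OC)=C\I | intermediate
21 | methyl (E)-3-iodo-2-(2-oxoethyl)prop-2-enoate | O=CC/C(C(=O)OC)=C\I | intermediate
22 | tert-butyl (4S)-4-(TBDPSO-methyl)-5-{(2R,3R)-3-[(1S,3E)-1-hydroxy-4-iodo-3-(methoxycarbonyl)but-3-en-1-yl]-4-methylidene-5-oxooxolan-2-yl}pentanoate | CC(C)(C)OC(=O)CC[C@H](CO[Si](c1ccccc1)(c1ccccc1)C(C)(C)C)C[C@H]1OC(=O)C(=C)[C@@H]1[C@@H](O)C/C(C(=O)OC)=C\I | intermediate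
23 | tert-butyl (4S)-4-(TBDPSO-methyl)-5-{(2R,3S)-3-[(1R,3E)-4-iodo-3-(methoxycarbonyl)-1-(2-methylpropanoyloxy)but-3-en-1-yl]-4-methylidene-5-oxooxolan-2-yl}pentanoate | CC(C)(C)OC(=O)CC[C@H](CO[Si](c1ccccc1)(c1ccccc1)C(C)(C)C)C[C@H]1OC(=O)C(=C)[C@@H]1[C@H](OC(=O)C(C)C)C/C(C(=O)OC)=C\I | intermediate
24 | (4S)-4-(TBDPSO-methyl)-5-{(2R,3S)-3-[(1R,3E)-4-iodo-3-(methoxycarbonyl)-1-(2-methylpropanoyloxy)but-3-en-1-yl]-4-methylidene-5-oxooxolan-2-yl}pentanoic acid | OC(=O)CC[C@H](CO[Si](c1ccccc1)(c1ccccc1)C(C)(C)C)C[C@H]1OC(=O)C(=C)[C@@H]1[C@H](OC(=O)C(C)C)C/C(C(=O)OC)=C\I | intermediate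
25 | 1,3-dioxoisoindolin-2-yl (4S)-4-(TBDPSO-methyl)-5-{(2R,3S)-3-[(1R,3E)-4-iodo-3-(methoxycarbonyl)-1-(2-methylpropanoyloxy)but-3-en-1-yl]-4-methylidene-5-oxooxolan-2-yl}pentanoate | O=C(CC[C@H](CO[Si](c1ccccc1)(c1ccccc1)C(C)(C)C)C[C@H]1OC(=O)C(=C)[C@@H]1[C@H](OC(=O)C(C)C)C/C(C(=O)OC)=C\I)ON1C(=O)c2ccccc2C1=O | intermediate
26 | methyl (3aS,4R,6E,10S,11aR)-10-(TBDPSO-methyl)-3-methylidene-4-(2-methylpropanoyloxy)-2-oxo-2,3,3a,4,5,8,9,10,11,11a-decahydrocyclodeca[b]furan-6-carboxylate | C=C1C(=O)O[C@@H]2C[C@@H](CO[Si](c3ccccc3)(c3ccccc3)C(C)(C)C)CC/C=C(/C(=O)OC)C[C@@H](OC(=O)C(C)C)[C@@H]12 | intermediate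
27 | methyl (3aS,4R,6E,10S,11aR)-10-(hydroxymethyl)-3-methylidene-4-(2-methylpropanoyloxy)-2-oxo-2,3,3a,4,5,8,9,10,11,11a-decahydrocyclodeca[b]furan-6-carboxylate (CNP0251148.1) | C=C1C(=O)O[C@@H]2C[C@@H](CO)CC/C=C(/C(=O)OC)C[C@@H](OC(=O)C(C)C)[C@@H]12 | target

**Count and risks**

Total step count: 17. Longest linear sequence: 13 steps (steps 1–7 and 12–17); steps 8–11 build the east piece.

Steps most likely to fail:

1. Step 16 (proposed new method). What may go wrong: the C2 radical may be reduced further, add 8-endo to the C11=C13 methylene lactone before it meets nickel, or couple between chains (oligomerization). Fallback, setting out from 25 and coming back at 26: 25 is irradiated with blue light with bis(catecholato)diboron in DMAc, where the radical is trapped at high boron concentration, to give the alkylboronic catechol ester F1. F1 is transesterified in the same flask with pinacol and Et3N to the primary alkylboronic pinacol ester F2. F2 is then closed under Suzuki–Miyaura conditions (Pd(OAc)2, SPhos, K3PO4, toluene–H2O, 80 °C, slow addition) to give 26; this is a two-electron transmetalation pathway with no free radical at the cyclization stage.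

2. Step 12. What may go wrong: the β,γ-double bond of aldehyde 21 may migrate into conjugation (with loss of iodide) in the aqueous acidic medium, and the C7/C8 diastereoselectivity may erode in water. Fallback, setting out from 14 and 20 and coming back at 22: 14 is converted with B2pin2 and Pd2(dba)3 (cat.) in toluene into the allylic pinacol boronate F3. 20 is hydrolysed separately (Amberlyst-15, wet acetone) and the crude aldehyde 21 is heated with F3 in dry toluene; this allylboration runs through a closed six-membered transition state without water or metal and gives the O-boryl adduct F4. Mild hydrolysis of F4 gives 22.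

3. Step 13. What may go wrong: the activated C8 oxygen may undergo β-elimination toward C7 or C9, or substitution at the hindered carbinol may not occur. Fallback, setting out from 22 and coming back at 23: Dess–Martin oxidation (NaHCO3-buffered, CH2Cl2) gives the C8 ketone F5. Corey–Bakshi–Shibata reduction ((S)-2-methyl-CBS-oxazaborolidine, catecholborane, toluene, −40 °C; reagent control) gives the 8R alcohol F6. Acylation of F6 with isobutyric anhydride and DMAP proceeds with retention to give 23.

**Further compounds**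

F1 | step 16 | methyl (2E,4R)-4-{(2R,3S)-2-[(2S)-4-(1,3,2-benzodioxaborol-2-yl)-2-(TBDPSO-methyl)butyl]-4-methylidene-5-oxooxolan-3-yl}-2-(iodomethylidene)-4-(2-methylpropanoyloxy)butanoate | B1(CC[C@H](CO[Si](c2ccccc2)(c2ccccc2)C(C)(C)C)C[C@H]2OC(=O)C(=C)[C@@H]2[C@H](OC(=O)C(C)C)C/C(C(=O)OC)=C\I)Oc2ccccc2O1
F2 | step 16 | methyl (2E,4R)-2-(iodomethylidene)-4-(2-methylpropanoyloxy)-4-{(2R,3S)-2-[(2S)-2-(TBDPSO-methyl)-4-(4,4,5,5-tetramethyl-1,3,2-dioxaborolan-2-yl)butyl]-4-methylidene-5-oxooxolan-3-yl}butanoate | CC1(C)OB(CC[C@H](CO[Si](c2ccccc2)(c2ccccc2)C(C)(C)C)C[C@H]2OC(=O)C(=C)[C@@H]2[C@H](OC(=O)C(C)C)C/C(C(=O)OC)=C\I)OC1(C)C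
F3 | step 12 | tert-butyl (S)-4-(TBDPSO-methyl)-5-{(R)-5-oxo-4-[(4,4,5,5-tetramethyl-1,3,2-dioxaborolan-2-yl)methyl]-2,5-dihydrofuran-2-yl}pentanoate | O=C1O[C@H](C[C@@H](CO[Si](c2ccccc2)(c2ccccc2)C(C)(C)C)CCC(=O)OC(C)(C)C)C=C1CB3OC(C)(C)C(C)(C)O3
F4 | step 12 | O-(4,4,5,5-tetramethyl-1,3,2-dioxaborolan-2-yl) derivative of 22 (boryl group on the C8 oxygen, 8S) | CC(C)(C)OC(=O)CC[C@H](CO[Si](c1ccccc1)(c1ccccc1)C(C)(C)C)C[C@H]1OC(=O)C(=C)[C@@H]1[C@@H](OB2OC(C)(C)C(C)(C)O2)C/C(C(=O)OC)=C\I
F5 | step 13 | tert-butyl (4S)-4-(TBDPSO-methyl)-5-{(2R,3S)-3-[(3E)-4-iodo-3-(methoxycarbonyl)but-3-enoyl]-4-methylidene-5-oxooxolan-2-yl}pentanoate | CC(C)(C)OC(=O)CC[C@H](CO[Si](c1ccccc1)(c1ccccc1)C(C)(C)C)C[C@H]1OC(=O)C(=C)[C@@H]1C(=O)C/C(C(=O)OC)=C\I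
F6 | step 13 | tert-butyl (4S)-4-(TBDPSO-methyl)-5-{(2R,3R)-3-[(1R,3E)-1-hydroxy-4-iodo-3-(methoxycarbonyl)but-3-en-1-yl]-4-methylidene-5-oxooxolan-2-yl}pentanoate | CC(C)(C)OC(=O)CC[C@H](CO[Si](c1ccccc1)(c1ccccc1)C(C)(C)C)C[C@H]1OC(=O)C(=C)[C@@H]1[C@H](O)C/C(C(=O)OC)=C\I
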